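You can hold every dosed flask against summer, where everything starts together: summer repeats the oak run, so the oak readings are its readings.

| setting | oak | birch | maple | noon | summer | autumn | winter |
|---|---|---|---|---|---|---|---|
| substrate | 1 mM | 1 mM | 1 mM | 1.0 mM | 1.0 mM | 1.0 mM (fed, over 2.5 min) | 1.0 mM |
| partner | 4 mM | 5.6 mM | 8.8 mM | 4.00 mM (fed, over 2.5 min) | 4.00 mM | 4.00 mM | 4.00 mM (in portions, 4, over 2.5 min) |
| remark | run made earlier | run made earlier | run made earlier | all else is in the flask from the start; the feed brings no volume worth counting | everything together at the start | all else is in the flask from the start; the feed brings no volume worth counting | first portion at the start, last at 2.5 min |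
| time |  |  |  | 3.0 min | 3.0 min | 3.0 min | 3.0 min |

| oak: time / min | oak: target / % | birch: time / min | birch: target / % | maple: time / min | maple: target / % |
|---|---|---|---|---|---|
| 0.417 | 31.6 | 0.250 | 30.5 | 0.417 | 53.2 |
| 0.833 | 39.2 | 0.333 | 37.9 | 0.833 | 61.1 |
| 1.33 | 45.4 | 0.500 | 44.0 | 1.33 | 65.3 |
| 1.50 | 45.7 | 0.833 | 48.3 | 1.50 | 65.5 |
| 2.00 | 46.8 | 1.33 | 52.4 | 2.00 | 65.1 |
| 2.50 | 47.7 | 2.00 | 56.0 | 2.50 | 67.4 |
| 3.00 | 46.3 | 3.00 | 56.6 | 3.00 | 69.2 |

(each reading ± 1 percentage point)

- which flask leads in amount of target, in percent of the substrate charged ("all alike" within 1.5 percentage points) (noon / summer / autumn / winter / all alike)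
- how much target is there at the end, in percent of the substrate charged: noon
- how much target is there at the end, in percent of the substrate charged: summer
- how much target is there at the end, in percent of the substrate charged: autumn
- how much target is there at the end, in percent of the substrate charged: winter

- steps that have been proposed: partner -> decomposed reagent; substrate + partner -> target; partner -> decomposition product; partner <-> dormant form

Write a target reading y as the exponent ln(1/(1−y)). In oak it stands at 0.622 at 3.00 min and at 0.380 at 0.417 min. The approach to the plateau then gives 0.442 min: this is the partner life, the time in which c_partner falls by a factor e. Maple, with 8.8 mM against oak's 4 mM, reads 0.403 min, so I take the loss as first-order in partner, with a life that is free of the charge.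

Each mM of partner then gives the same exposure, ∫c_partner dt, whenever it enters, provided it is spent by the end. Summer is therefore the zero of the scale, and noon's ceiling is the oak reading, 46.3 %. For a floor, count all of noon's partner as entering at 2.50 min, which gives 34.4 %. To tighten this, I reckon with that life that the steady feed leaves 5.68 % of the exposure unspent at 3.0 min, so my noon is 44.4 %. For winter I reckon, counting the last portion by itself, that 8.06 % stays unspent, so my winter is 43.5 %. I commit to summer leading.

The forecast names noon: noon 49.5 % (43 % to 55 %), summer 47 %, autumn 11 %, winter 48 %. It holds that “some loss looks higher-order”, and its noon stands above my ceiling.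

The flask gives summer in the lead: noon 44.5 %, summer 46.9 %, autumn 8.08 %, winter 43.4 %.

    partner → decomposed reagent (k = 0.0300 s⁻¹)
    substrate + partner → target, rate k2*[substrate]^2*[partner] (k = 7600 M⁻² s⁻¹)
    partner → decomposition product (k = 2.70 × 10⁻⁵ s⁻¹)
    partner ⇌ dormant form (K = 0.130, k = 0.00270 s⁻¹)

Noon's 44.5 % lies inside the bracket, though that flask still holds 7.6 % of its partner unbound at the end, more than the 5.68 % I reckoned unspent. Now take the autumn flask with 10 mM of partner in place of 4.00 mM. With the life 0.442 min free of the charge, exposure grows 2.50 times, and I expect the share of partner left at 3.00 min to stay put. That share reads 0.73 % against autumn's 0.69 %. The neighbour flask holds 17.4 % target, 2.15 times autumn's 8.08 %, with 82.6 % of the substrate still there.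

The earlier runs and the new flask were generated by integration for an exercise.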